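**Strategy**

Numbering: C1 (CH–CH3), C2 (CH–OAc), C4 (CH–side chain), C6 (CH2OAc), C8 (OH); C11 is the side-chain methine. The carbocycle C1–C2–C3–C4–C4a–C8a (ring B) is grown from the five-membered ring of a 3-substituted 7-alkoxyindan-1-one by insertion of a CH–CH3 unit from diazoethane into the aryl–carbonyl bond. This one-carbon enlargement exploits the array C8a–C1(CH3)–C2(O): in one operation it creates C1 with its methyl group and moves the carbonyl to C2, where the acetoxy group sits. The indanone already carries the C4/C11 stereodiad, set by rhodium-catalysed hydroacylation of a styrene made from (S)-β-citronellene. The epimerisable C1 is then fixed together with C2 by a dynamic reduction.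

Key step: step 9

Assumption: the ligand enantiomers written in steps 8 and 10 follow the usual sense of induction of these catalyst families; if a trial run shows the opposite sense, the mirror-image ligand is used and nothing else changes.

**Route**

Step 1
Reactants: 1 (S)-3,7-dimethylocta-1,6-diene ((S)-β-citronellene)
Product: 2 (S)-3,7-dimethyloct-6-en-2-one
Conditions: PdCl2 (10 mol%), CuCl (co-catalyst), O2 (1 atm), DMF/H2O 7:1, rt
Reagents that add atoms: water, O
Why: Tsuji–Wacker oxidation: Markovnikov hydroxypalladation turns only the monosubstituted alkene into the methyl ketone, the trisubstituted alkene is too hindered to react, and the allylic stereocenter (later C11) is not touched.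

Step 2
Reactants: 2 (S)-3,7-dimethyloct-6-en-2-one
Product: 4 (S)-3,7-dimethylocta-1,6-dien-2-yl trifluoromethanesulfonate, via lithium enolate 3 (not isolated)
Conditions: LiN(i-Pr)2 (1.1 equiv), THF, −78 °C; then PhNTf2, −78 → 0 °C
Reagents that add atoms: N-phenylbis(trifluoromethanesulfonimide), O=S(=O)(N(c1ccccc1)S(=O)(=O)C(F)(F)F)C(F)(F)F
Why: Kinetic deprotonation by the hindered amide base occurs at the methyl group and not at the tertiary α-carbon, so O-sulfonylation of the enolate should give the 1,1-disubstituted enol triflate without epimerisation.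

Step 3
Reactants: 4 (S)-3,7-dimethylocta-1,6-dien-2-yl trifluoromethanesulfonate
Product: 5 (S)-2-(3,7-dimethylocta-1,6-dien-2-yl)-4,4,5,5-tetramethyl-1,3,2-dioxaborolane
Conditions: B2pin2, PdCl2(PPh3)2 (3 mol%), PPh3, KOPh, toluene, 50 °C
Reagents that add atoms: bis(pinacolato)diboron, CC1(C)OB(OC1(C)C)B1OC(C)(C)C(C)(C)O1
Why: Miyaura borylation of the alkenyl triflate (oxidative addition, transmetalation with the phenoxide-activated diboron, reductive elimination) keeps the position of the double bond and the adjacent stereocenter.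

Step 4
Reactants: 6 3-bromo-5-(hydroxymethyl)phenol
Product: 7 [3-bromo-5-(methoxymethoxy)phenyl]methanol
Conditions: MOMCl, K2CO3, acetone, 0 °C → rt
Reagents that add atoms: chloromethyl methyl ether, COCCl
Why: Williamson-type O-alkylation: K2CO3 deprotonates only the phenol, so the MOM group, needed later as ortho-directing group and as the last protecting group, goes on the phenol oxygen alone.

Step 5
Reactants: 7 [3-bromo-5-(methoxymethoxy)phenyl]methanol
Product: 8 {[3-bromo-5-(methoxymethoxy)benzyl]oxy}triisopropylsilane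
Conditions: TIPSCl, imidazole, DMF, rt
Reagents that add atoms: chlorotriisopropylsilane, CC(C)[Si](Cl)(C(C)C)C(C)C
Why: Silylation of the primary benzylic alcohol gives a bulky ether that neither directs nor suffers lithiation and should survive all steps up to step 11.

Step 6
Reactants: 8 {[3-bromo-5-(methoxymethoxy)benzyl]oxy}triisopropylsilane
Product: 11 2-bromo-6-(methoxymethoxy)-4-{[(triisopropylsilyl)oxy]methyl}benzaldehyde, via aryllithium 9 (not isolated), via lithium hemiaminal alkoxide 10 (not isolated)
Conditions: LiN(i-Pr)2 (1.1 equiv), THF, −78 °C; DMF, −78 °C; then H2O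
Reagents that add atoms: N,N-dimethylformamide, CN(C)C=O
Why: Directed ortho-lithiation: the C–H between Br and OMOM is the most acidic position (inductive effect of bromine, coordination by the acetal oxygen), the amide base does not exchange the bromide and the aryllithium does not lose LiBr at −78 °C, so formylation with DMF places the aldehyde carbon (later C2) between the oxygen-bearing carbon and the brominated carbon.

Step 7
Reactants: 11 2-bromo-6-(methoxymethoxy)-4-{[(triisopropylsilyl)oxy]methyl}benzaldehyde; 5 (S)-2-(3,7-dimethylocta-1,6-dien-2-yl)-4,4,5,5-tetramethyl-1,3,2-dioxaborolane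
Product: 12 2-[(S)-3,7-dimethylocta-1,6-dien-2-yl]-6-(methoxymethoxy)-4-{[(triisopropylsilyl)oxy]methyl}benzaldehyde
Conditions: Pd(OAc)2 (3 mol%), SPhos (6 mol%), K3PO4, toluene/H2O, 60 °C
Reagents that add atoms: none
Why: Suzuki–Miyaura coupling of the ortho-formyl aryl bromide with the alkenylboronate forms the aryl–C4 bond under mild base that leaves the aldehyde and the allylic stereocenter unchanged.

Step 8
Reactants: 12 2-[(S)-3,7-dimethylocta-1,6-dien-2-yl]-6-(methoxymethoxy)-4-{[(triisopropylsilyl)oxy]methyl}benzaldehyde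
Product: 13 (S)-7-(methoxymethoxy)-3-[(S)-6-methylhept-5-en-2-yl]-5-{[(triisopropylsilyl)oxy]methyl}indan-1-one
Conditions: [Rh((S)-BINAP)]BF4 (5 mol%), CH2Cl2, rt
Reagents that add atoms: none
Why: Rhodium-catalysed asymmetric intramolecular alkene hydroacylation, known for 2-(alk-1-en-2-yl)benzaldehydes (aldehyde C–H oxidative addition, hydrometalation of the 1,1-disubstituted alkene, C–C reductive elimination to the five-membered ketone); the BINAP ligand selects the alkene face in the hydrometalation and so should set the new centre (S) (the later C4) next to the existing side-chain stereocenter.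

Step 9
Reactants: 13 (S)-7-(methoxymethoxy)-3-[(S)-6-methylhept-5-en-2-yl]-5-{[(triisopropylsilyl)oxy]methyl}indan-1-one
Product: 14 (4S)-8-(methoxymethoxy)-1-methyl-4-[(S)-6-methylhept-5-en-2-yl]-6-{[(triisopropylsilyl)oxy]methyl}-3,4-dihydronaphthalen-2(1H)-one (mixture of C1 epimers)
Conditions: CH3CHN2 (2 equiv, pre-made cold Et2O solution), Sc(OTf)3 (10 mol%), toluene/CH2Cl2, −78 °C
Reagents that add atoms: diazoethane, CC=[N+]=[N-]
Why: Sc(OTf)3, held as a six-membered chelate between the ketone oxygen and the peri methoxymethoxy oxygen, activates the carbonyl of 13 for addition of the diazo carbon, and the resulting β-alkoxy diazonium betaine loses N2 with 1,2-shift of the aryl carbon (the future C8a) from the carbonyl carbon to the new CH(CH3) carbon, so that the carbonyl carbon becomes C2 and the inserted carbon becomes C1. The closest known reaction type is the Büchner–Curtius–Schlotterbeck (Tiffeneau–Demjanov-type) homologation of 1-indanones and 1-tetralones with diazoalkanes, in which the aryl group migrates. No ring is closed by cyclisation: the five-membered ring is enlarged by one carbon through the migration. The new stereocenter C1 is not controlled here and need not be, because it is benzylic and α to the ketone, epimerises readily and both epimers are used in step 10; C4 and C11 are untouched because C4 is β to the carbonyl. The step needs aryl over CH2 migration, which the electron-rich ortho-alkoxy aryl ring should secure, and a single homologation, which the loss of the chelate and the α-branching in 14, the low temperature and the limited amount of diazoethane should secure.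

Step 10
Reactants: 14 (4S)-8-(methoxymethoxy)-1-methyl-4-[(S)-6-methylhept-5-en-2-yl]-6-{[(triisopropylsilyl)oxy]methyl}-3,4-dihydronaphthalen-2(1H)-one (mixture of C1 epimers)
Product: 15 (1R,2S,4S)-8-(methoxymethoxy)-1-methyl-4-[(S)-6-methylhept-5-en-2-yl]-6-{[(triisopropylsilyl)oxy]methyl}-1,2,3,4-tetrahydronaphthalen-2-ol
Conditions: RuCl(p-cymene)[(S,S)-TsDPEN] (2 mol%), HCO2H/Et3N 5:2, DMF, 40 °C
Reagents that add atoms: none
Why: Noyori–Ikariya asymmetric transfer hydrogenation under dynamic kinetic resolution: C1 of 14 epimerises through the enol under the amine-buffered conditions, the catalyst delivers hydride to the carbonyl face that gives (2S), and it does so fast only on the C1 epimer whose methyl group (held pseudoaxial by the peri C8 oxygen) lies opposite to the incoming hydride, so both epimers should converge on the 1,2-cis (1R,2S) alcohol with the fixed (4S) centre cis to both.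

Step 11
Reactants: 15 (1R,2S,4S)-8-(methoxymethoxy)-1-methyl-4-[(S)-6-methylhept-5-en-2-yl]-6-{[(triisopropylsilyl)oxy]methyl}-1,2,3,4-tetrahydronaphthalen-2-ol
Product: 16 (1R,2S,4S)-6-(hydroxymethyl)-8-(methoxymethoxy)-1-methyl-4-[(S)-6-methylhept-5-en-2-yl]-1,2,3,4-tetrahydronaphthalen-2-ol
Conditions: n-Bu4NF, THF, 0 °C → rt
Reagents that add atoms: none
Why: Fluoride cleaves the Si–O bond of the primary silyl ether; the MOM ether, the secondary alcohol and the alkene are inert.

Step 12
Reactants: 16 (1R,2S,4S)-6-(hydroxymethyl)-8-(methoxymethoxy)-1-methyl-4-[(S)-6-methylhept-5-en-2-yl]-1,2,3,4-tetrahydronaphthalen-2-ol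
Product: 17 (1R,2S,4S)-2-acetoxy-6-(acetoxymethyl)-8-(methoxymethoxy)-1-methyl-4-[(S)-6-methylhept-5-en-2-yl]-1,2,3,4-tetrahydronaphthalene
Conditions: Ac2O, pyridine, DMAP (cat.), CH2Cl2, rt
Reagents that add atoms: acetic anhydride, CC(=O)OC(C)=O
Why: DMAP-catalysed acylation esterifies the primary and the secondary alcohol; the phenol is still masked, so no phenyl acetate can form.

Step 13
Reactants: 17 (1R,2S,4S)-2-acetoxy-6-(acetoxymethyl)-8-(methoxymethoxy)-1-methyl-4-[(S)-6-methylhept-5-en-2-yl]-1,2,3,4-tetrahydronaphthalene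
Product: 19 (1R,2S,4S)-2-acetoxy-6-(acetoxymethyl)-8-hydroxy-1-methyl-4-[(S)-6-methylhept-5-en-2-yl]-1,2,3,4-tetrahydronaphthalene (CNP0210401.2), via aryl trimethylsilyl ether 18 (not isolated)
Conditions: TMSOTf, 2,2′-bipyridyl, CH2Cl2, 0 °C; then H2O
Reagents that add atoms: none
Why: The silyl triflate–bipyridyl pair converts the aromatic MOM ether into the aryl silyl ether under buffered aprotic conditions that spare both acetates and the trisubstituted alkene, and hydrolysis on work-up frees the phenol.

**Compound list**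

1 | (S)-3,7-dimethylocta-1,6-diene ((S)-β-citronellene) | C=C[C@@H](C)CCC=C(C)C | starting material
2 | (S)-3,7-dimethyloct-6-en-2-one | CC(=O)[C@@H](C)CCC=C(C)C | intermediate
3 | lithium (S)-3,7-dimethylocta-1,6-dien-2-olate (not isolated) | [Li]OC(=C)[C@@H](C)CCC=C(C)C | intermediate
4 | (S)-3,7-dimethylocta-1,6-dien-2-yl trifluoromethanesulfonate | C=C(OS(=O)(=O)C(F)(F)F)[C@@H](C)CCC=C(C)C | intermediate
5 | (S)-2-(3,7-dimethylocta-1,6-dien-2-yl)-4,4,5,5-tetramethyl-1,3,2-dioxaborolane | C=C(B1OC(C)(C)C(C)(C)O1)[C@@H](C)CCC=C(C)C | intermediate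
6 | 3-bromo-5-(hydroxymethyl)phenol | OCc1cc(O)cc(Br)c1 | starting material
7 | [3-bromo-5-(methoxymethoxy)phenyl]methanol | OCc1cc(OCOC)cc(Br)c1 | intermediate
8 | {[3-bromo-5-(methoxymethoxy)benzyl]oxy}triisopropylsilane | COCOc1cc(CO[Si](C(C)C)(C(C)C)C(C)C)cc(Br)c1 | intermediate
9 | 2-bromo-6-(methoxymethoxy)-4-{[(triisopropylsilyl)oxy]methyl}phenyllithium (not isolated) | [Li]c1c(Br)cc(CO[Si](C(C)C)(C(C)C)C(C)C)cc1OCOC | intermediate
10 | lithium (dimethylamino)(aryl)methanolate, the DMF adduct of 9 (not isolated) | [Li]OC(N(C)C)c1c(Br)cc(CO[Si](C(C)C)(C(C)C)C(C)C)cc1OCOC | intermediate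
11 | 2-bromo-6-(methoxymethoxy)-4-{[(triisopropylsilyl)oxy]methyl}benzaldehyde | O=Cc1c(Br)cc(CO[Si](C(C)C)(C(C)C)C(C)C)cc1OCOC | intermediate
12 | 2-[(S)-3,7-dimethylocta-1,6-dien-2-yl]-6-(methoxymethoxy)-4-{[(triisopropylsilyl)oxy]methyl}benzaldehyde | O=Cc1c(C(=C)[C@@H](C)CCC=C(C)C)cc(CO[Si](C(C)C)(C(C)C)C(C)C)cc1OCOC | intermediate
13 | (S)-7-(methoxymethoxy)-3-[(S)-6-methylhept-5-en-2-yl]-5-{[(triisopropylsilyl)oxy]methyl}indan-1-one | O=C1C[C@@H]([C@@H](C)CCC=C(C)C)c2cc(CO[Si](C(C)C)(C(C)C)C(C)C)cc(OCOC)c21 | intermediate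
14 | (4S)-8-(methoxymethoxy)-1-methyl-4-[(S)-6-methylhept-5-en-2-yl]-6-{[(triisopropylsilyl)oxy]methyl}-3,4-dihydronaphthalen-2(1H)-one, mixture of C1 epimers | CC1C(=O)C[C@@H]([C@@H](C)CCC=C(C)C)c2cc(CO[Si](C(C)C)(C(C)C)C(C)C)cc(OCOC)c21 | intermediate
15 | (1R,2S,4S)-8-(methoxymethoxy)-1-methyl-4-[(S)-6-methylhept-5-en-2-yl]-6-{[(triisopropylsilyl)oxy]methyl}-1,2,3,4-tetrahydronaphthalen-2-ol | CC(C)[Si](C(C)C)(C(C)C)OCc1cc(OCOC)c2c(c1)[C@H]([C@@H](C)CCC=C(C)C)C[C@H](O)[C@@H]2C | intermediate
16 | (1R,2S,4S)-6-(hydroxymethyl)-8-(methoxymethoxy)-1-methyl-4-[(S)-6-methylhept-5-en-2-yl]-1,2,3,4-tetrahydronaphthalen-2-ol | OCc1cc(OCOC)c2c(c1)[C@H]([C@@H](C)CCC=C(C)C)C[C@H](O)[C@@H]2C | intermediate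
17 | (1R,2S,4S)-2-acetoxy-6-(acetoxymethyl)-8-(methoxymethoxy)-1-methyl-4-[(S)-6-methylhept-5-en-2-yl]-1,2,3,4-tetrahydronaphthalene | CC(=O)OCc1cc(OCOC)c2c(c1)[C@H]([C@@H](C)CCC=C(C)C)C[C@H](OC(C)=O)[C@@H]2C | intermediate
18 | C8 trimethylsilyl ether of 19 (not isolated) | CC(=O)OCc1cc(O[Si](C)(C)C)c2c(c1)[C@H]([C@@H](C)CCC=C(C)C)C[C@H](OC(C)=O)[C@@H]2C | intermediate
19 | (1R,2S,4S)-2-acetoxy-6-(acetoxymethyl)-8-hydroxy-1-methyl-4-[(S)-6-methylhept-5-en-2-yl]-1,2,3,4-tetrahydronaphthalene (CNP0210401.2) | CC(=O)OCc1cc(O)c2c(c1)[C@H]([C@@H](C)CCC=C(C)C)C[C@H](OC(C)=O)[C@@H]2C | target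

**Step count and risks**

Total step count: 13. Longest linear sequence: 10 steps (steps 4 to 13; the branch of steps 1 to 3 joins at step 7).

Steps most likely to fail:

1. Step 9 (ring enlargement). The hindered, electron-rich aryl ketone may add diazoethane slowly, the CH2 group may migrate in part, or the product may be homologated a second time. The fallback sets out from 13 and comes back at 14 and runs through a β-oxido carbenoid. 1,1-Dibromoethane is lithiated with LiN(i-Pr)2 in THF at −95 °C in the presence of 13, the 1,1-dibromoethyllithium adds to the carbonyl group, and aqueous work-up should give the dibromo carbinol F1. Treatment of F1 with n-BuLi (2.2 equiv, THF, −95 → −40 °C) deprotonates the alcohol and exchanges one bromine for lithium. The carbenoid then loses LiBr with 1,2-shift of the aryl carbon and should give the lithium enolate F2 of the ring-enlarged ketone, which is protonated with AcOH at −78 °C to 14. This is a known semipinacol-type one-carbon ring enlargement and again relies on the migratory aptitude of the aryl group.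

2. Step 8 (hydroacylation). The acyl rhodium hydride may decarbonylate, the 1,1-disubstituted alkene may isomerise, or facial selectivity may be poor if ligand and side-chain stereocenter are mismatched. The fallback sets out from 4 and 11 and comes back at 13 and goes through an indenone. Triflate 4 with LiN(i-Pr)2 (2.2 equiv, THF, −78 → 0 °C) eliminates to the lithium acetylide F3, which is silylated in the same flask with Me3SiCl to the silyl alkyne F4. Larock annulation of bromo aldehyde 11 with F4 (Pd(OAc)2, Na2CO3, n-Bu4NCl, DMA, 100 °C) should give the 2-silylindenone F5, with the silyl group next to the carbonyl. Protodesilylation with buffered fluoride (n-Bu4NF/AcOH, THF, −20 °C, short contact to spare the silyl ether) should give the indenone F6. Copper hydride conjugate reduction (Cu(OAc)2, (S)-DTBM-SEGPHOS or its mirror image as the sense requires, (EtO)2MeSiH, t-BuOH, toluene, 0 °C) then sets the ring stereocenter under ligand control and returns to 13.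

3. Step 10 (dynamic reduction). Epimerisation at C1 may be too slow relative to reduction, or catalyst control over the carbonyl face may be too weak, so that the 1,4-trans series is carried along. The fallback sets out from 14 and comes back at 15 and uses substrate control with recycling. LiBH(s-Bu)3 (THF, −78 °C) reduces each C1 epimer from the face opposite the pseudoaxial C1 methyl group and should give 15 together with its (1S,2R,4S) isomer F7. After chromatographic separation F7 is oxidised back to 14 with Dess–Martin periodinane (CH2Cl2, rt), re-equilibrated at C1 with Et3N and reduced again.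

Further compounds
F1 | step 9 | (3S)-1-(1,1-dibromoethyl)-7-(methoxymethoxy)-3-[(S)-6-methylhept-5-en-2-yl]-5-{[(triisopropylsilyl)oxy]methyl}indan-1-ol, mixture of C1 epimers | CC(Br)(Br)C1(O)C[C@@H]([C@@H](C)CCC=C(C)C)c2cc(CO[Si](C(C)C)(C(C)C)C(C)C)cc(OCOC)c21
F2 | step 9 | lithium enolate of 14 (C1=C2 enolate) | [Li]OC1=C(C)c2c(OCOC)cc(CO[Si](C(C)C)(C(C)C)C(C)C)cc2[C@H]([C@@H](C)CCC=C(C)C)C1
F3 | step 8 | lithium (S)-3,7-dimethyloct-6-en-1-yn-1-ide | [Li]C#C[C@@H](C)CCC=C(C)C
F4 | step 8 | (S)-(3,7-dimethyloct-6-en-1-yn-1-yl)trimethylsilane | C[Si](C)(C)C#C[C@@H](C)CCC=C(C)C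
F5 | step 8 | 7-(methoxymethoxy)-3-[(S)-6-methylhept-5-en-2-yl]-5-{[(triisopropylsilyl)oxy]methyl}-2-(trimethylsilyl)inden-1-one | O=C1C([Si](C)(C)C)=C([C@@H](C)CCC=C(C)C)c2cc(CO[Si](C(C)C)(C(C)C)C(C)C)cc(OCOC)c21
F6 | step 8 | 7-(methoxymethoxy)-3-[(S)-6-methylhept-5-en-2-yl]-5-{[(triisopropylsilyl)oxy]methyl}inden-1-one | O=C1C=C([C@@H](C)CCC=C(C)C)c2cc(CO[Si](C(C)C)(C(C)C)C(C)C)cc(OCOC)c21
F7 | step 10 | (1S,2R,4S)-8-(methoxymethoxy)-1-methyl-4-[(S)-6-methylhept-5-en-2-yl]-6-{[(triisopropylsilyl)oxy]methyl}-1,2,3,4-tetrahydronaphthalen-2-ol | CC(C)[Si](C(C)C)(C(C)C)OCc1cc(OCOC)c2c(c1)[C@H]([C@@H](C)CCC=C(C)C)C[C@@H](O)[C@H]2C
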